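**Plan**

1. Numbering: the acid chain runs from C1′ (CO2H) to C12′ (ester C=O), with methyls on C5′, C9′, C11′ and OH on C10′. The core is numbered as a 1,2,6,7,8,8a-hexahydronaphthalene (C1 acyl/CH3, C2 OH/CH3, C6 CH3, C8 ester O, ring A = C1–C4a/C8a, ring B = C4a–C8a). The enabling feature is the unsubstituted C6′=C7′ ethene between the methyl-bearing alkenes C4′=C5′ and C8′=C9′: each neighbour can be carried as a geometrically fixed alkenyl iodide and the ethene as a 1-stannyl-2-boryl linchpin.
2. Cuts, last bond first: C5′–C6′ and C7′–C8′; the C12′–O–C8 ester; C10′–C11′ (aldol) in the acid; in the core the acyl C–C bond at C1, C2–CH3, C3=C4 and C4a=C5 (both rings), C2–C3, C1–CH3, C1–C8a and C8a–C≡C.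
3. Forward: a citronellene-derived alkynyl epoxide is opened by cyanoacetate to a lactone that carries C1, C8a and C8; the lactone is opened to an acyclic dienyne enone. Ring B and then ring A arise in one tandem metathesis. C2 methyl and the hydroxypropanoyl chain follow, then the ester with the iodo acid, then the three-component coupling and fluoride deprotection.
4. Stereochemistry: C6 from (S)-citronellene; C8 from amine-catalysed chlorination and C8a from anti acetylide addition, each carried through one SN2 inversion; C1 from lactone enolate methylation anti to its two neighbours; C2 from methyl addition to the bicyclic dienone anti to the C1 methyl; C10′/C11′ from an auxiliary-controlled anti aldol. Alkene geometry comes from anti hydroiodination (4Z), syn carboalumination (8E), olefination (2E) and hydrostannylation (6E), all retained in the coupling.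

Key step: step 25

Assumption: the (2S,5S) enantiomer of 2,5-diphenylpyrrolidine is taken to deliver the 2R chloride in step 2; if the sense is the reverse, the antipodal amine is used and nothing else changes.

**Route**

Step 1
Reactants: 1 (S)-3,7-dimethylocta-1,6-diene
Product: 3 (4S)-4-methylhex-5-enal, via ozonide 2 (not isolated)
Conditions: O3 (1 equiv, dye end-point), CH2Cl2, −78 °C; then PPh3, −78 to 23 °C
Reagents that add atoms: ozone (O=[O+][O-])
Why: Ozonolysis with reductive work-up cleaves the electron-rich trisubstituted alkene much faster than the vinyl group, so one equivalent of ozone should give the aldehyde with the C6 stereocentre untouched.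

Step 2
Reactants: 3 (4S)-4-methylhex-5-enal
Product: 5 (3S,4R,6S)-4-chloro-6-methyl-1-(trimethylsilyl)oct-7-en-1-yn-3-ol, via chloro aldehyde 4 (not isolated)
Conditions: N-chlorosuccinimide, (2S,5S)-2,5-diphenylpyrrolidine (10 mol %), CH2Cl2, 0 to 23 °C; crude 4 added to Me3SiC≡CLi (from Me3SiC≡CH, n-BuLi), THF, −78 °C; then H2O
Reagents that add atoms: N-chlorosuccinimide (O=C1CCC(=O)N1Cl); ethynyltrimethylsilane (C#C[Si](C)(C)C)
Why: Enamine-catalysed α-chlorination sets the C–Cl centre (the later C8) under catalyst control, and the lithium acetylide then adds to the α-chloro aldehyde anti to chlorine (Cornforth model) to give the anti chlorohydrin and so the later C8a centre.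

Step 3
Reactants: 5 (3S,4R,6S)-4-chloro-6-methyl-1-(trimethylsilyl)oct-7-en-1-yn-3-ol
Product: 6 (2S,3S)-2-ethynyl-3-[(2S)-2-methylbut-3-en-1-yl]oxirane
Conditions: KOH, EtOH, 23 °C
Reagents that add atoms: none
Why: Williamson ring closure of the anti chlorohydrin is stereospecific (inversion at the C–Cl carbon) and should give the trans epoxide, while ethoxide also cleaves the alkynyl C–Si bond.

Step 4
Reactants: 6 (2S,3S)-2-ethynyl-3-[(2S)-2-methylbut-3-en-1-yl]oxirane; 7 methyl cyanoacetate
Product: 9 (3S,4S,5S)-4-ethynyl-3-methyl-5-[(2S)-2-methylbut-3-en-1-yl]-2-oxooxolane-3-carbonitrile, via cyano lactone 8 (not isolated)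
Conditions: NaOMe, MeOH, 60 °C; then MeI, 23 °C
Reagents that add atoms: iodomethane (CI)
Why: The cyanoacetate anion should open the epoxide by SN2 attack at the activated propargylic carbon with inversion, the released alkoxide lactonises onto the methyl ester to a cis-4,5-disubstituted lactone, and C-methylation of the nitrile-stabilised lactone enolate occurs on the face opposite the ethynyl and alkyl groups, which sets the quaternary C1 centre.

Step 5
Reactants: 9 (3S,4S,5S)-4-ethynyl-3-methyl-5-[(2S)-2-methylbut-3-en-1-yl]-2-oxooxolane-3-carbonitrile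
Product: 11 (2S,3S,4S,6S)-2-cyano-3-ethynyl-N-methoxy-N,2,6-trimethyl-4-[(triethylsilyl)oxy]oct-7-enamide, via hydroxy amide 10 (not isolated)
Conditions: Me2AlN(OMe)Me (from MeNHOMe and Me3Al), CH2Cl2, 0 to 23 °C; aq. potassium sodium tartrate; then Et3SiCl, imidazole, DMF, 0 °C
Reagents that add atoms: N,O-dimethylhydroxylamine (CNOC); chlorotriethylsilane (CC[Si](Cl)(CC)CC)
Why: Weinreb aminolysis of the cyano-activated lactone opens the ring without touching a stereocentre, and immediate silylation of the released secondary alcohol prevents relactonisation.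

Step 6
Reactants: 11 (2S,3S,4S,6S)-2-cyano-3-ethynyl-N-methoxy-N,2,6-trimethyl-4-[(triethylsilyl)oxy]oct-7-enamide
Product: 12 (4S,5S,6S,8S)-5-ethynyl-4,8-dimethyl-3-oxo-6-[(triethylsilyl)oxy]deca-1,9-diene-4-carbonitrile
Conditions: CH2=CHMgBr (3 equiv), THF, −20 to 0 °C; cold 1 M HCl
Reagents that add atoms: vinylmagnesium bromide (C=C[Mg]Br)
Why: In this Weinreb ketone synthesis the Grignard adduct is held as a chelated tetrahedral intermediate that gives the vinyl ketone only on acidic quench, and the hindered tertiary nitrile should not react at this temperature.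

Step 7
Reactants: 12 (4S,5S,6S,8S)-5-ethynyl-4,8-dimethyl-3-oxo-6-[(triethylsilyl)oxy]deca-1,9-diene-4-carbonitrile
Product: 13 (1S,6S,8S,8aS)-1,6-dimethyl-2-oxo-8-[(triethylsilyl)oxy]-1,2,6,7,8,8a-hexahydronaphthalene-1-carbonitrile
Conditions: second-generation Grubbs catalyst (5 mol %), CH2Cl2 (2 mM), 40 °C
Reagents that add atoms: none
Why: In this tandem ring-closing enyne–diene metathesis the ruthenium carbene should load on the unhindered terminal alkene rather than the electron-poor enone, close ring B onto the alkyne (6-exo) and then close ring A from the resulting vinyl carbene onto the enone, which gives the cross-ring dienone with the four stereocentres untouched.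

Step 8
Reactants: 13 (1S,6S,8S,8aS)-1,6-dimethyl-2-oxo-8-[(triethylsilyl)oxy]-1,2,6,7,8,8a-hexahydronaphthalene-1-carbonitrile
Product: 14 (1S,2R,6S,8S,8aS)-2-hydroxy-1,2,6-trimethyl-8-[(triethylsilyl)oxy]-1,2,6,7,8,8a-hexahydronaphthalene-1-carbonitrile
Conditions: CeCl3, MeLi, THF, −78 °C; then H2O, −78 °C
Reagents that add atoms: methyllithium (C[Li])
Why: 1,2-Addition of the weakly basic organocerium reagent to the non-enolisable dienone should occur on the face syn to the slender nitrile and H-8a, because the other face is screened by the C1 methyl group and the C8 silyloxy group, which sets the tertiary carbinol at C2, and the ketone reacts far faster than the nitrile.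

Step 9
Reactants: 14 (1S,2R,6S,8S,8aS)-2-hydroxy-1,2,6-trimethyl-8-[(triethylsilyl)oxy]-1,2,6,7,8,8a-hexahydronaphthalene-1-carbonitrile
Product: 15 (1S,2R,6S,8S,8aS)-1,2,6-trimethyl-8-[(triethylsilyl)oxy]-2-[(trimethylsilyl)oxy]-1,2,6,7,8,8a-hexahydronaphthalene-1-carbonitrile
Conditions: 1-(trimethylsilyl)imidazole, CH2Cl2, 23 °C
Reagents that add atoms: 1-(trimethylsilyl)imidazole (C[Si](C)(C)n1ccnc1)
Why: Neutral silylation masks the tertiary alcohol so that no alkoxide β to the nitrile, which could fragment by retro-addition, is present in the next step.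

Step 10
Reactants: 15 (1S,2R,6S,8S,8aS)-1,2,6-trimethyl-8-[(triethylsilyl)oxy]-2-[(trimethylsilyl)oxy]-1,2,6,7,8,8a-hexahydronaphthalene-1-carbonitrile
Product: 17 3-hydroxy-1-[(1R,2R,6S,8S,8aS)-1,2,6-trimethyl-8-[(triethylsilyl)oxy]-2-[(trimethylsilyl)oxy]-1,2,6,7,8,8a-hexahydronaphthalen-1-yl]propan-1-one, via ketimine 16 (not isolated)
Conditions: LiCH2CH2OLi (from ClCH2CH2OH, n-BuLi, then lithium naphthalenide, THF, −78 °C), −78 to −40 °C; then aq. AcOH/NaOAc (pH 5), THF, 0 to 23 °C
Reagents that add atoms: 2-chloroethanol (OCCCl); water (O)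
Why: An organolithium adds only once to a nitrile because the N-lithio ketimine is inert to further attack, so the β-oxido organolithium should deliver the 3-hydroxypropanoyl ketone after mild hydrolysis of the imine.

Step 11
Reactants: 17 3-hydroxy-1-[(1R,2R,6S,8S,8aS)-1,2,6-trimethyl-8-[(triethylsilyl)oxy]-2-[(trimethylsilyl)oxy]-1,2,6,7,8,8a-hexahydronaphthalen-1-yl]propan-1-one
Product: 18 1-[(1R,2R,6S,8S,8aS)-2,8-dihydroxy-1,2,6-trimethyl-1,2,6,7,8,8a-hexahydronaphthalen-1-yl]-3-hydroxypropan-1-one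
Conditions: HF·pyridine, pyridine, THF, 0 to 23 °C
Reagents that add atoms: none
Why: Buffered fluoride desilylation removes both silyl ethers without the acid-catalysed ionisation to which the tertiary dienyl alcohol is prone.

Step 12
Reactants: 18 1-[(1R,2R,6S,8S,8aS)-2,8-dihydroxy-1,2,6-trimethyl-1,2,6,7,8,8a-hexahydronaphthalen-1-yl]-3-hydroxypropan-1-one
Product: 19 3-[(tert-butyldimethylsilyl)oxy]-1-[(1R,2R,6S,8S,8aS)-2,8-dihydroxy-1,2,6-trimethyl-1,2,6,7,8,8a-hexahydronaphthalen-1-yl]propan-1-one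
Conditions: t-BuMe2SiCl (1.05 equiv), imidazole, CH2Cl2, 0 °C
Reagents that add atoms: tert-butyldimethylsilyl chloride (CC(C)(C)[Si](C)(C)Cl)
Why: Silylation with one equivalent of the bulky chloride should select the primary hydroxyl over the hindered secondary C8 and the tertiary C2 hydroxyls.

Step 13
Reactants: 20 prop-2-yn-1-ol
Product: 22 (2E)-3-iodo-2-methylprop-2-en-1-ol, via alkenylalane 21 (not isolated)
Conditions: Me3Al, Cp2ZrCl2 (25 mol %), CH2Cl2, 0 to 23 °C; then I2, THF, −30 °C; aq. K2CO3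
Reagents that add atoms: trimethylaluminium (C[Al](C)C); iodine (II)
Why: Zirconium-catalysed carboalumination (Negishi) adds methyl and aluminium syn across the alkyne with aluminium at the terminus, and iodinolysis of the alkenyl–aluminium bond with retention gives the E iodide.

Step 14
Reactants: 22 (2E)-3-iodo-2-methylprop-2-en-1-ol
Product: 23 (2E)-3-iodo-2-methylprop-2-enal
Conditions: MnO2, CH2Cl2, 23 °C
Reagents that add atoms: none
Why: MnO2 oxidises the allylic alcohol selectively to the enal without touching the alkenyl iodide or its geometry.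

Step 15
Reactants: 23 (2E)-3-iodo-2-methylprop-2-enal; 24 (4R)-4-benzyl-3-propanoyl-1,3-oxazolidin-2-one
Product: 26 (4R)-4-benzyl-3-[(2S,3R,4E)-3-hydroxy-5-iodo-2,4-dimethylpent-4-enoyl]-1,3-oxazolidin-2-one, via silyl aldolate 25 (not isolated)
Conditions: MgCl2 (10 mol %), Et3N, Me3SiCl, EtOAc, 23 °C; then CF3CO2H, MeOH
Reagents that add atoms: none
Why: In this magnesium-halide-catalysed anti-aldol reaction of an N-acyl oxazolidinone, soft enolisation gives the chelated Z enolate, the non-enolisable enal adds on the face away from the benzyl group through a boat-like transition state and silylation of the aldolate drives turnover, which should set the 2S and 3R centres together.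

Step 16
Reactants: 26 (4R)-4-benzyl-3-[(2S,3R,4E)-3-hydroxy-5-iodo-2,4-dimethylpent-4-enoyl]-1,3-oxazolidin-2-one
Product: 27 (4R)-4-benzyl-3-[(2S,3R,4E)-5-iodo-2,4-dimethyl-3-[(triethylsilyl)oxy]pent-4-enoyl]-1,3-oxazolidin-2-one
Conditions: Et3SiOTf, 2,6-lutidine, CH2Cl2, −78 °C
Reagents that add atoms: triethylsilyl trifluoromethanesulfonate (CC[Si](CC)(CC)OS(=O)(=O)C(F)(F)F)
Why: Silylation with the silyl triflate and a hindered base protects the secondary alcohol so that it cannot compete in the later esterification.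

Step 17
Reactants: 27 (4R)-4-benzyl-3-[(2S,3R,4E)-5-iodo-2,4-dimethyl-3-[(triethylsilyl)oxy]pent-4-enoyl]-1,3-oxazolidin-2-one
Product: 29 (2S,3R,4E)-5-iodo-2,4-dimethyl-3-[(triethylsilyl)oxy]pent-4-enoic acid, via peroxy acid 28 (not isolated)
Conditions: LiOH, H2O2, THF/H2O, 0 °C; then Na2SO3; 1 M HCl to pH 3
Reagents that add atoms: hydrogen peroxide (OO)
Why: Hydroperoxide attacks the exocyclic imide carbonyl selectively (standard oxazolidinone auxiliary cleavage) and releases the acid and the recoverable auxiliary without epimerising the α-centre.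

Step 18
Reactants: 19 3-[(tert-butyldimethylsilyl)oxy]-1-[(1R,2R,6S,8S,8aS)-2,8-dihydroxy-1,2,6-trimethyl-1,2,6,7,8,8a-hexahydronaphthalen-1-yl]propan-1-one; 29 (2S,3R,4E)-5-iodo-2,4-dimethyl-3-[(triethylsilyl)oxy]pent-4-enoic acid
Product: 31 (1R,2R,6S,8S,8aS)-1-{3-[(tert-butyldimethylsilyl)oxy]propanoyl}-2-hydroxy-1,2,6-trimethyl-1,2,6,7,8,8a-hexahydronaphthalen-8-yl (2S,3R,4E)-5-iodo-2,4-dimethyl-3-[(triethylsilyl)oxy]pent-4-enoate, via mixed anhydride 30 (not isolated)
Conditions: 2,4,6-trichlorobenzoyl chloride, Et3N, THF, 23 °C; then 19, DMAP, toluene, 23 to 40 °C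
Reagents that add atoms: none
Why: In this Yamaguchi esterification the mixed anhydride is attacked at its aliphatic carbonyl by the secondary C8 alcohol under DMAP catalysis, and the tertiary C2 hydroxyl is too hindered to be acylated.

Step 19
Reactants: 32 ethyl but-2-ynoate
Product: 33 ethyl (2Z)-3-iodobut-2-enoate
Conditions: NaI, AcOH, 115 °C
Reagents that add atoms: sodium iodide ([Na+].[I-])
Why: Conjugate hydroiodination of the ynoate proceeds by anti addition of iodide and a proton and gives the Z β-iodo enoate.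

Step 20
Reactants: 33 ethyl (2Z)-3-iodobut-2-enoate
Product: 34 (2Z)-3-iodobut-2-en-1-ol
Conditions: i-Bu2AlH, CH2Cl2, −78 °C; H2O
Reagents that add atoms: none
Why: Hydride reduction of the conjugated ester at low temperature gives the allylic alcohol without reducing or isomerising the alkenyl iodide.

Step 21
Reactants: 34 (2Z)-3-iodobut-2-en-1-ol
Product: 35 (2Z)-3-iodobut-2-enal
Conditions: MnO2, CH2Cl2, 23 °C
Reagents that add atoms: none
Why: Allylic oxidation with MnO2 gives the enal with the Z geometry retained.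

Step 22
Reactants: 36 (diethoxyphosphoryl)acetic acid; 37 2-(trimethylsilyl)ethanol
Product: 38 2-(trimethylsilyl)ethyl (diethoxyphosphoryl)acetate
Conditions: DCC, DMAP (cat.), CH2Cl2, 0 to 23 °C
Reagents that add atoms: none
Why: Steglich esterification gives the fluoride-labile ester of the phosphonoacetic acid under neutral conditions.

Step 23
Reactants: 35 (2Z)-3-iodobut-2-enal; 38 2-(trimethylsilyl)ethyl (diethoxyphosphoryl)acetate
Product: 39 2-(trimethylsilyl)ethyl (2E,4Z)-5-iodohexa-2,4-dienoate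
Conditions: LiCl, i-Pr2NEt, MeCN, 23 °C
Reagents that add atoms: none
Why: Horner–Wadsworth–Emmons olefination under mild LiCl/amine conditions forms the new alkene with E geometry and leaves the base-sensitive Z β-iodo alkene unchanged.

Step 24
Reactants: 40 2-ethynyl-4,4,5,5-tetramethyl-1,3,2-dioxaborolane; 41 tributyltin hydride
Product: 42 tributyl[(E)-2-(4,4,5,5-tetramethyl-1,3,2-dioxaborolan-2-yl)ethenyl]stannane
Conditions: AIBN (cat.), neat, 80 °C
Reagents that add atoms: none
Why: In this radical hydrostannylation the stannyl radical adds to the terminal alkyne carbon (the vinyl radical is stabilised next to boron) and reversible stannyl radical addition equilibrates the product to the E alkene.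

Step 25
Reactants: 39 2-(trimethylsilyl)ethyl (2E,4Z)-5-iodohexa-2,4-dienoate; 42 tributyl[(E)-2-(4,4,5,5-tetramethyl-1,3,2-dioxaborolan-2-yl)ethenyl]stannane; 31 (1R,2R,6S,8S,8aS)-1-{3-[(tert-butyldimethylsilyl)oxy]propanoyl}-2-hydroxy-1,2,6-trimethyl-1,2,6,7,8,8a-hexahydronaphthalen-8-yl (2S,3R,4E)-5-iodo-2,4-dimethyl-3-[(triethylsilyl)oxy]pent-4-enoate
Product: 44 calbistrin D protected as its 2-(trimethylsilyl)ethyl ester C10′ triethylsilyl ether and primary tert-butyldimethylsilyl ether, via trienyl boronate 43 (not isolated)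
Conditions: 39, 42, PdCl2(MeCN)2 (5 mol %), DMF, 23 °C, dark; then 31, Pd(PPh3)4 (10 mol %), TlOEt, THF/H2O, 23 °C
Reagents that add atoms: none
Why: Oxidative addition of zerovalent palladium into the C–I bond of the electron-poor dienyl iodide 39, transmetalation from the tin terminus of 42 and reductive elimination forge C5′–C6′ under base-free conditions in which the pinacol boronate cannot transmetalate, so trienyl boronate 43 accumulates. TlOEt then converts the boronate into a borate that transmetalates to the alkenylpalladium iodide formed from the hindered iodide 31, and reductive elimination forges C7′–C8′. The closest known reaction type is the one-pot Stille/Suzuki–Miyaura coupling of a 1-stannyl-2-boryl ethene with two different alkenyl halides. No ring is closed and no stereocentre is formed. The step needs chemoselectivity (tin before boron, each iodide used once) and retention of the 4Z, 6E and 8E geometries; the first is secured by the order of addition and the base-gated activation of boron, the second by stereoretentive oxidative addition, transmetalation and reductive elimination at sp2 carbon. The mild base, 23 °C and exclusion of light should spare the tetraene, the β-silyloxy ketone and the tertiary dienyl alcohol.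

Step 26
Reactants: 44 calbistrin D protected as its 2-(trimethylsilyl)ethyl ester C10′ triethylsilyl ether and primary tert-butyldimethylsilyl ether
Product: 45 calbistrin D
Conditions: (Me2N)3S+ Me3SiF2− (TASF), DMF, 0 to 23 °C; pH 7 phosphate buffer
Reagents that add atoms: none
Why: Fluoride attack on silicon triggers β-elimination of the silylethyl ester (loss of ethylene and Me3SiF) and cleaves both silyl ethers in the same operation, under conditions mild enough that the β-hydroxy ketones should neither eliminate nor undergo retro-aldol cleavage.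

**Compound list**

1 | (S)-3,7-dimethylocta-1,6-diene [(S)-β-citronellene] | CC(C)=CCC[C@H](C)C=C | starting material
2 | 3,3-dimethyl-5-[(3S)-3-methylpent-4-en-1-yl]-1,2,4-trioxolane (ozonide) | CC1(C)OOC(CC[C@H](C)C=C)O1 | intermediate (not isolated)
3 | (4S)-4-methylhex-5-enal | O=CCC[C@H](C)C=C | intermediate
4 | (2R,4S)-2-chloro-4-methylhex-5-enal | O=C[C@H](Cl)C[C@H](C)C=C | intermediate (not isolated)
5 | (3S,4R,6S)-4-chloro-6-methyl-1-(trimethylsilyl)oct-7-en-1-yn-3-ol | C[Si](C)(C)C#C[C@H](O)[C@H](Cl)C[C@H](C)C=C | intermediate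
6 | (2S,3S)-2-ethynyl-3-[(2S)-2-methylbut-3-en-1-yl]oxirane | C#C[C@@H]1O[C@H]1C[C@H](C)C=C | intermediate
7 | methyl cyanoacetate | N#CCC(=O)OC | starting material
8 | (4R,5S)-4-ethynyl-5-[(2S)-2-methylbut-3-en-1-yl]-2-oxooxolane-3-carbonitrile (C3 epimers, present as the sodium enolate) | O=C1O[C@@H](C[C@H](C)C=C)[C@@H](C#C)C1C#N | intermediate (not isolated)
9 | (3S,4S,5S)-4-ethynyl-3-methyl-5-[(2S)-2-methylbut-3-en-1-yl]-2-oxooxolane-3-carbonitrile | O=C1O[C@@H](C[C@H](C)C=C)[C@@H](C#C)[C@@]1(C)C#N | intermediate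
10 | (2S,3S,4S,6S)-2-cyano-3-ethynyl-4-hydroxy-N-methoxy-N,2,6-trimethyloct-7-enamide | O[C@@H](C[C@H](C)C=C)[C@@H](C#C)[C@@](C)(C#N)C(=O)N(C)OC | intermediate (not isolated)
11 | (2S,3S,4S,6S)-2-cyano-3-ethynyl-N-methoxy-N,2,6-trimethyl-4-[(triethylsilyl)oxy]oct-7-enamide | CC[Si](CC)(CC)O[C@@H](C[C@H](C)C=C)[C@@H](C#C)[C@@](C)(C#N)C(=O)N(C)OC | intermediate
12 | (4S,5S,6S,8S)-5-ethynyl-4,8-dimethyl-3-oxo-6-[(triethylsilyl)oxy]deca-1,9-diene-4-carbonitrile | CC[Si](CC)(CC)O[C@@H](C[C@H](C)C=C)[C@@H](C#C)[C@@](C)(C#N)C(=O)C=C | intermediate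
13 | (1S,6S,8S,8aS)-1,6-dimethyl-2-oxo-8-[(triethylsilyl)oxy]-1,2,6,7,8,8a-hexahydronaphthalene-1-carbonitrile | CC[Si](CC)(CC)O[C@H]1C[C@H](C)C=C2C=CC(=O)[C@](C)(C#N)[C@H]21 | intermediate
14 | (1S,2R,6S,8S,8aS)-2-hydroxy-1,2,6-trimethyl-8-[(triethylsilyl)oxy]-1,2,6,7,8,8a-hexahydronaphthalene-1-carbonitrile | CC[Si](CC)(CC)O[C@H]1C[C@H](C)C=C2C=C[C@@](C)(O)[C@](C)(C#N)[C@H]21 | intermediate
15 | (1S,2R,6S,8S,8aS)-1,2,6-trimethyl-8-[(triethylsilyl)oxy]-2-[(trimethylsilyl)oxy]-1,2,6,7,8,8a-hexahydronaphthalene-1-carbonitrile | CC[Si](CC)(CC)O[C@H]1C[C@H](C)C=C2C=C[C@@](C)(O[Si](C)(C)C)[C@](C)(C#N)[C@H]21 | intermediate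
16 | 3-imino-3-[(1S,2R,6S,8S,8aS)-1,2,6-trimethyl-8-[(triethylsilyl)oxy]-2-[(trimethylsilyl)oxy]-1,2,6,7,8,8a-hexahydronaphthalen-1-yl]propan-1-ol (ketimine) | CC[Si](CC)(CC)O[C@H]1C[C@H](C)C=C2C=C[C@@](C)(O[Si](C)(C)C)[C@](C)(C(=N)CCO)[C@H]21 | intermediate (not isolated)
17 | 3-hydroxy-1-[(1R,2R,6S,8S,8aS)-1,2,6-trimethyl-8-[(triethylsilyl)oxy]-2-[(trimethylsilyl)oxy]-1,2,6,7,8,8a-hexahydronaphthalen-1-yl]propan-1-one | CC[Si](CC)(CC)O[C@H]1C[C@H](C)C=C2C=C[C@@](C)(O[Si](C)(C)C)[C@](C)(C(=O)CCO)[C@H]21 | intermediate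
18 | 1-[(1R,2R,6S,8S,8aS)-2,8-dihydroxy-1,2,6-trimethyl-1,2,6,7,8,8a-hexahydronaphthalen-1-yl]-3-hydroxypropan-1-one | O[C@H]1C[C@H](C)C=C2C=C[C@@](C)(O)[C@](C)(C(=O)CCO)[C@H]21 | intermediate
19 | 3-[(tert-butyldimethylsilyl)oxy]-1-[(1R,2R,6S,8S,8aS)-2,8-dihydroxy-1,2,6-trimethyl-1,2,6,7,8,8a-hexahydronaphthalen-1-yl]propan-1-one | O[C@H]1C[C@H](C)C=C2C=C[C@@](C)(O)[C@](C)(C(=O)CCO[Si](C)(C)C(C)(C)C)[C@H]21 | intermediate
20 | prop-2-yn-1-ol | C#CCO | starting material
21 | dimethylaluminium (2E)-3-(dimethylalumanyl)-2-methylprop-2-en-1-olate (alkenylalane) | C[Al](C)OC/C(C)=C/[Al](C)C | intermediate (not isolated)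
22 | (2E)-3-iodo-2-methylprop-2-en-1-ol | OC/C(C)=C/I | intermediate
23 | (2E)-3-iodo-2-methylprop-2-enal | O=C/C(C)=C/I | intermediate
24 | (4R)-4-benzyl-3-propanoyl-1,3-oxazolidin-2-one | CCC(=O)N1[C@H](Cc2ccccc2)COC1=O | starting material
25 | (4R)-4-benzyl-3-[(2S,3R,4E)-5-iodo-2,4-dimethyl-3-[(trimethylsilyl)oxy]pent-4-enoyl]-1,3-oxazolidin-2-one | I/C=C(\C)[C@H](O[Si](C)(C)C)[C@H](C)C(=O)N1[C@H](Cc2ccccc2)COC1=O | intermediate (not isolated)
26 | (4R)-4-benzyl-3-[(2S,3R,4E)-3-hydroxy-5-iodo-2,4-dimethylpent-4-enoyl]-1,3-oxazolidin-2-one | I/C=C(\C)[C@H](O)[C@H](C)C(=O)N1[C@H](Cc2ccccc2)COC1=O | intermediate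
27 | (4R)-4-benzyl-3-[(2S,3R,4E)-5-iodo-2,4-dimethyl-3-[(triethylsilyl)oxy]pent-4-enoyl]-1,3-oxazolidin-2-one | I/C=C(\C)[C@H](O[Si](CC)(CC)CC)[C@H](C)C(=O)N1[C@H](Cc2ccccc2)COC1=O | intermediate
28 | (2S,3R,4E)-5-iodo-2,4-dimethyl-3-[(triethylsilyl)oxy]pent-4-eneperoxoic acid | I/C=C(\C)[C@H](O[Si](CC)(CC)CC)[C@H](C)C(=O)OO | intermediate (not isolated)
29 | (2S,3R,4E)-5-iodo-2,4-dimethyl-3-[(triethylsilyl)oxy]pent-4-enoic acid | I/C=C(\C)[C@H](O[Si](CC)(CC)CC)[C@H](C)C(=O)O | intermediate
30 | (2S,3R,4E)-5-iodo-2,4-dimethyl-3-[(triethylsilyl)oxy]pent-4-enoic 2,4,6-trichlorobenzoic anhydride | I/C=C(\C)[C@H](O[Si](CC)(CC)CC)[C@H](C)C(=O)OC(=O)c1c(Cl)cc(Cl)cc1Cl | intermediate (not isolated)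
31 | (1R,2R,6S,8S,8aS)-1-{3-[(tert-butyldimethylsilyl)oxy]propanoyl}-2-hydroxy-1,2,6-trimethyl-1,2,6,7,8,8a-hexahydronaphthalen-8-yl (2S,3R,4E)-5-iodo-2,4-dimethyl-3-[(triethylsilyl)oxy]pent-4-enoate (core locants as in 19) | I/C=C(\C)[C@H](O[Si](CC)(CC)CC)[C@H](C)C(=O)O[C@H]1C[C@H](C)C=C2C=C[C@@](C)(O)[C@](C)(C(=O)CCO[Si](C)(C)C(C)(C)C)[C@H]21 | intermediate
32 | ethyl but-2-ynoate | CC#CC(=O)OCC | starting material
33 | ethyl (2Z)-3-iodobut-2-enoate | CCOC(=O)/C=C(/C)I | intermediate
34 | (2Z)-3-iodobut-2-en-1-ol | OC/C=C(/C)I | intermediate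
35 | (2Z)-3-iodobut-2-enal | O=C/C=C(/C)I | intermediate
36 | (diethoxyphosphoryl)acetic acid | CCOP(=O)(CC(=O)O)OCC | starting material
37 | 2-(trimethylsilyl)ethanol | C[Si](C)(C)CCO | starting material
38 | 2-(trimethylsilyl)ethyl (diethoxyphosphoryl)acetate | CCOP(=O)(CC(=O)OCC[Si](C)(C)C)OCC | intermediate
39 | 2-(trimethylsilyl)ethyl (2E,4Z)-5-iodohexa-2,4-dienoate | CC(=C/C=C/C(=O)OCC[Si](C)(C)C)/I | intermediate
40 | 2-ethynyl-4,4,5,5-tetramethyl-1,3,2-dioxaborolane | C#CB1OC(C)(C)C(C)(C)O1 | starting material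
41 | tributyltin hydride | CCCC[SnH](CCCC)CCCC | starting material
42 | tributyl[(E)-2-(4,4,5,5-tetramethyl-1,3,2-dioxaborolan-2-yl)ethenyl]stannane | CCCC[Sn](CCCC)(CCCC)/C=C/B1OC(C)(C)C(C)(C)O1 | intermediate
43 | 2-(trimethylsilyl)ethyl (2E,4Z,6E)-5-methyl-7-(4,4,5,5-tetramethyl-1,3,2-dioxaborolan-2-yl)hepta-2,4,6-trienoate | CC(=C/C=C/C(=O)OCC[Si](C)(C)C)/C=C/B1OC(C)(C)C(C)(C)O1 | intermediate (not isolated)
44 | calbistrin D protected as its 2-(trimethylsilyl)ethyl ester, C10′ triethylsilyl ether and primary tert-butyldimethylsilyl ether | CC(=C/C=C/C(=O)OCC[Si](C)(C)C)/C=C/C=C(\C)[C@H](O[Si](CC)(CC)CC)[C@H](C)C(=O)O[C@H]1C[C@H](C)C=C2C=C[C@@](C)(O)[C@](C)(C(=O)CCO[Si](C)(C)C(C)(C)C)[C@H]21 | intermediate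
45 | calbistrin D | CC(=C/C=C/C(=O)O)/C=C/C=C(\C)[C@H](O)[C@H](C)C(=O)O[C@H]1C[C@H](C)C=C2C=C[C@@](C)(O)[C@](C)(C(=O)CCO)[C@H]21 | target

**Step count and risks**

Total: 26 steps. Longest linear sequence: 15 steps (steps 1–12, 18, 25, 26, from compound 1).

Steps most likely to fail:

Step 4. The carbanion may attack the non-propargylic oxirane carbon or open the epoxide in SN2′ fashion to an allenyl alcohol, so that regiocontrol in the C1–C8a bond formation is lost. Fallback from 5, rejoining at 8: the C1–C8a bond is made by displacement at an open-chain activated centre. Chlorohydrin 5 is converted with MeSO2Cl and Et3N into the propargylic mesylate F1. Sodium methyl cyanoacetate displaces the mesylate with inversion to give the chloro cyano ester F2. LiOH in aqueous THF hydrolyses the ester and removes the alkynyl silyl group, and warming closes the lactone by intramolecular carboxylate displacement of chloride, again with inversion. Each centre is inverted once, as in steps 3 and 4, so cyano lactone 8 results and is methylated (NaOMe, MeI) to 9 as before.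

Step 7. The carbene may load on the wrong partner, or methylidene transfer to the alkyne may precede ring closure, which leads to five-membered ring closure or oligomers. Fallback from 11, rejoining at 13: the rings are closed one at a time. Weinreb amide 11 has a single alkene and undergoes plain 6-exo ring-closing enyne metathesis (second-generation Grubbs catalyst, CH2Cl2, 40 °C) to the ring B vinylcyclohexene F3. Vinylmagnesium bromide then gives the trienone F4. Ring-closing diene metathesis between the ring vinyl group and the enone closes ring A to 13.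

Step 10. The β-oxido organolithium may decompose by loss of ethylene faster than it adds to the hindered nitrile. Fallback from 15, rejoining at 17: the two carbons and the oxygen are introduced separately. Vinyllithium adds to nitrile 15, and hydrolysis of the metalloimine gives the vinyl ketone F5. Conjugate borylation with bis(pinacolato)diboron (CuCl, NaOt-Bu, bis[2-(diphenylphosphino)phenyl] ether, MeOH, THF) gives the β-boryl ketone F6. Oxidation with NaBO3 in THF/H2O gives hydroxy ketone 17.

Further compounds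

F1 | step 4 | (3S,4R,6S)-4-chloro-6-methyl-1-(trimethylsilyl)oct-7-en-1-yn-3-yl methanesulfonate | C[Si](C)(C)C#C[C@H](OS(C)(=O)=O)[C@H](Cl)C[C@H](C)C=C
F2 | step 4 | methyl (3R,4R,6S)-4-chloro-2-cyano-6-methyl-3-[(trimethylsilyl)ethynyl]oct-7-enoate (C2 epimers) | C[Si](C)(C)C#C[C@@H](C(C#N)C(=O)OC)[C@H](Cl)C[C@H](C)C=C
F3 | step 7 | (2S)-2-cyano-2-[(1S,4S,6S)-2-ethenyl-4-methyl-6-[(triethylsilyl)oxy]cyclohex-2-en-1-yl]-N-methoxy-N-methylpropanamide | CC[Si](CC)(CC)O[C@H]1C[C@H](C)C=C(C=C)[C@H]1[C@@](C)(C#N)C(=O)N(C)OC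
F4 | step 7 | (2S)-2-[(1S,4S,6S)-2-ethenyl-4-methyl-6-[(triethylsilyl)oxy]cyclohex-2-en-1-yl]-2-methyl-3-oxopent-4-enenitrile | CC[Si](CC)(CC)O[C@H]1C[C@H](C)C=C(C=C)[C@H]1[C@@](C)(C#N)C(=O)C=C
F5 | step 10 | 1-[(1R,2R,6S,8S,8aS)-1,2,6-trimethyl-8-[(triethylsilyl)oxy]-2-[(trimethylsilyl)oxy]-1,2,6,7,8,8a-hexahydronaphthalen-1-yl]prop-2-en-1-one | CC[Si](CC)(CC)O[C@H]1C[C@H](C)C=C2C=C[C@@](C)(O[Si](C)(C)C)[C@](C)(C(=O)C=C)[C@H]21
F6 | step 10 | 3-(4,4,5,5-tetramethyl-1,3,2-dioxaborolan-2-yl)-1-[(1R,2R,6S,8S,8aS)-1,2,6-trimethyl-8-[(triethylsilyl)oxy]-2-[(trimethylsilyl)oxy]-1,2,6,7,8,8a-hexahydronaphthalen-1-yl]propan-1-one | CC[Si](CC)(CC)O[C@H]1C[C@H](C)C=C2C=C[C@@](C)(O[Si](C)(C)C)[C@](C)(C(=O)CCB3OC(C)(C)C(C)(C)O3)[C@H]21
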